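## Analysis of the target

The target 10 is a C2-symmetric 3,3''-biflavanone: two 7-hydroxy-5-methoxy-2-(4-methoxyphenyl)chroman-4-one units joined by the single bond C3–C3'' between the α-carbons of the two C4 ketones. It has four contiguous stereocentres, (2S,3R,2''S,3''R); in each ring C the anisyl group on C2 and the C3–C3'' bond are trans, and since both halves are 2S this trans relationship alone fixes C3 and C3''. Each C3–H is α to a ketone and β to the aryloxy oxygen O1, so base epimerises C3 or opens ring C to a chalcone and destroys C2 as well; the C2–O1 bonds are p-methoxybenzylic ethers, and rings A are phloroglucinol-type arenes that oxidise easily once O7 is free. The hard parts are the bond between two hindered, like-polarised α-carbons that cannot be handled as enolates, the two stereocentres on each side of it, and the distinction between O5 (methyl) and O7 (free) on each ring A. The feature used is that C3 and C3'' are the β-carbons of the C3=C4 enol ethers of two identical (2S)-flavanones: joining two such styrene-like double bonds head to head gives C3–C3'' together with a C4–C4'' bond that bears an oxygen on each carbon and can be cut again to the two ketones. The O5-methyl/O7-free pattern is that of a flavanone 7-O-glycoside after methylation and loss of the sugar, so naringin looks like a ready source of each half; it was not used, because its chelated 5-OH is not methylated dependably by diazomethane, basic methylation opens ring C, and the commercial glycoside is a mixture of C2 epimers that hot acid erodes further. The monomer is therefore made with O7 benzylated from the start and C2 set by an asymmetric aryl addition.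

## Retrosynthetic reasoning

**10 ⇒ 9 (O7–H, O7''–H).** The target is traced to its 7,7''-dibenzyl ether 9. Benzyl groups leave by hydrogenolysis, without the base that would epimerise C3 or open ring C and without the Lewis acid that would cleave the O5 methyl ethers next to C4=O. O7 also has to stay covered during the oxidation one step earlier.

**9 ⇒ 8 (C4=O and C4''=O joined to C4–C4'').** The two carbonyl carbons of 9 are connected in thought, each keeping its oxygen as a hydroxyl. This gives the cyclobutane-1,2-diol 8, whose ring atoms are C3, C4, C4'' and C3''. It is the retron of an oxidative glycol cleavage. The 1,4-diketone, hard to assemble from two ketone α-carbons, becomes a four-membered ring that a cycloaddition can build. The forward cleavage also supplies the two-electron oxidation that any union of two enol derivatives at their β-carbons needs. It has to cut a trans-diol, which ring strain and two benzylic carbinol carbons should make possible.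

**8 ⇒ 7 (O–Si).** The two hydroxyls are masked as tert-butyldimethylsilyl ethers in 7, because they originate from enol ether oxygens. The forward step is a fluoride cleavage kept close to neutral, since the bis-benzylic diol would ionise under acid.

**7 ⇒ 6 + 6 (C3–C3'' and C4–C4'').** The cyclobutane of 7 is cut into two molecules of the silyl enol ether 6. This is the only cut that gives two identical halves, each holding every atom of one flavanone unit. The forward [2+2] photodimerisation joins two carbons of the same polarity without an enolate. It must be head to head, and each molecule of 6 must react on the face away from its C2 anisyl group. The cis ring fusions then leave only the C2-symmetric anti dimer.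

**6 ⇒ 5 (enol O–Si).** The enol ether 6 comes from the (2S)-flavanone 5 by soft enolisation, which avoids a free enolate and so keeps ring C closed and C2 intact.

**5 ⇒ 3 + 4 (C2–aryl).** Cutting the bond between C2 and the anisyl ring leads to the flat chromone 3 and the boronic acid 4. The single stereocentre of the monomer is then set by a chiral catalyst under neutral conditions, and all O-alkylations are done before a base-sensitive flavanone exists.

**3 ⇒ 2 ⇒ 1 (O5–CH3, then O7–benzyl).** The methyl ether on the chelated O5 needs forcing basic conditions, which the chromone 2 tolerates. The benzyl ether goes first onto the more acidic, unchelated 7-OH of the dihydroxychromone 1.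

## Alternatives that were turned down

**Alternative 1:** The bonds C2–C3 and C2''–C3'' are cut, with C3–C3'' already present as the central single bond of an (E,E)-diene.

- Key step: the substrate is (2R,3E,5E,7R)-2,7-bis(4-methoxybenzyloxy)octa-3,5-diene A2. Deprotonation of both benzylic CH2 groups and two [2,3]-Wittig shifts would turn these carbons into C2 and C2'' and give the diol A1, 1,4-bis(4-methoxyphenyl)-2,3-di[(E)-prop-1-enyl]butane-1,4-diol. Its propenyl groups stand for C4 and C4''.
- For it: the [2,3]-Wittig rearrangement is an established reaction. Its five-membered transition state passes the configuration of the two allylic C–O centres on to C3 and C3''. E-alkenes favour the anti relationship between the new carbinol and the new C3 centre, which is the one needed. On precedent for the central step this alternative is stronger than the chosen route.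
- Against: the p-methoxy groups lower the acidity of the benzylic positions and raise the share of [1,2]-shift. The second shift has to occur next to a lithium alkoxide and a fresh stereocentre. The anti preference of aryl-substituted carbanions with E-alkenes is only moderate.
- Against, step economy: A1 contains neither ring A nor either ketone. Two alkene cleavages, two aryl additions, two oxidations and two O1–C8a ring closures must follow, the later ones on retro-aldol-prone β-hydroxy ketones.
- Comparison: in the chosen route every carbon of 10 is present in 6 before the key step and only three steps follow it. What it gives up is precedent.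

**Alternative 2:** The bonds C4–C4a and C4''–C4a'' are cut.

- Key step: the cis-fused dilactone A4, 3,6-bis(4-methoxyphenyl)tetrahydrofuro[3,4-c]furan-1,4-dione, already holds C2, C3, C3'', C2'' and both O1 atoms. Two equivalents of 2-fluoro-6-methoxy-4-(triisopropylsilyloxy)phenyllithium A5 would open both lactones to the bis(aryl ketone) diol A3. Each freed C2 alkoxide would later displace the fluorine on C8a to close ring C.
- For it: it is convergent and two-directional. The four stereocentres sit in a rigid bicycle before the coupling, and O5/O7 are differentiated inside A5. Every step belongs to a known reaction class, so it is stronger than the chosen route on precedent and on the O7 problem.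
- Against, structure: mapping 10 onto A4 shows that the 2,3-trans flavanone arrangement requires both anisyl groups on the concave face, cis to the acyl carbon on the neighbouring bridgehead. This is the crowded endo,endo isomer and not the exo,exo one that this ring system normally adopts. It would also be needed as one enantiomer.
- Against, mechanism: A5 is an ortho-fluoroaryllithium and goes to an aryne on warming. The lactone α-hydrogens at C3 and C3'' are acidic and β to a carboxylate leaving group. A3 is a double aldol whose alkoxides can cleave C2–C3 by retro-aldol before the slow substitution on a donor-rich ring occurs.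
- Comparison: the chosen route never places a C2 alkoxide β to a ketone and uses no base once C3–C3'' exists.

**Alternative 3:** Both rings A are cut off, at C8–C8a and C5–C4a in each half.

- Key step: the bis(α-bromo enone) A7 is two 5-bromo-2-(4-methoxyphenyl)-2,3-dihydropyran-4-one units joined at C3. It would react twice with 1,1-dimethoxy-3-(trimethylsilyloxy)buta-1,3-diene A8. After cycloaddition, elimination of the bromine and of one methoxy group per ring would aromatise both rings A and give A6, the 7,7''-bis(trimethylsilyl) ether of 10.
- For it: the diene places a methoxy group on C5 and a labile silyl ether on C7 directly. The end game is one trivial desilylation. On this point it is stronger than the chosen route, which spends a benzylation and a hydrogenolysis on O7.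
- Against, strategy: the key step does not make C3–C3''. That bond must already be in A7, and forming it between two dihydropyranone α-carbons meets the same enolate problems without a solution.
- Against, mechanism: C8a carries the ring oxygen, so the enone is a vinylogous ester and a poor partner for an electron-rich diene. The conditions needed to force the addition and to eliminate the bromine act on a C3–H that is α to the ketone and β to O1, so ring opening and loss of the C3/C3'' configuration threaten, twice on one molecule.
- Comparison: the chosen route starts from finished rings A and spends its one uncertain step on the C3–C3'' bond itself.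

Key step: step 5

Assumption: the (S)-configured biaryl diphosphine is taken to deliver the aryl group to the C2 face that gives the (2S)-flavanone, by analogy with the sense of addition to cyclic enones; if the sense is the opposite, the (R)-ligand is used and nothing else changes.

## Route

Step 1
Reactants: 1 5,7-dihydroxy-4H-chromen-4-one
Product: 2 7-(benzyloxy)-5-hydroxy-4H-chromen-4-one
Conditions: BnBr (1.05 equiv), K2CO3, acetone, reflux
Reagents that add atoms: benzyl bromide, BrCc1ccccc1
Why: Williamson ether synthesis; the 7-OH is the more acidic, unchelated phenol, while the 5-OH is held in a hydrogen bond to C4=O, so one equivalent of benzyl bromide should give the 7-ether selectively.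

Step 2
Reactants: 2 7-(benzyloxy)-5-hydroxy-4H-chromen-4-one
Product: 3 7-(benzyloxy)-5-methoxy-4H-chromen-4-one
Conditions: MeI (excess), K2CO3, DMF, 50 °C
Reagents that add atoms: iodomethane, CI
Why: Williamson methylation of the chelated 5-OH, which needs excess reagent and heat; the chromone tolerates this because it has no C2 stereocentre and cannot open to a chalcone as a flavanone would.

Step 3
Reactants: 3 7-(benzyloxy)-5-methoxy-4H-chromen-4-one; 4 4-methoxyphenylboronic acid
Product: 5 (2S)-7-(benzyloxy)-5-methoxy-2-(4-methoxyphenyl)-2,3-dihydro-4H-chromen-4-one
Conditions: 4 (2 equiv), [Rh(OH)(cod)]2 (2.5 mol%), (S)-MeO-F12-BIPHEP (5.5 mol%), PhMe–H2O, 25 °C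
Reagents that add atoms: none
Why: Rhodium-catalysed asymmetric 1,4-addition of an arylboronic acid to a chromone (Hayashi–Miyaura type); the aryl–rhodium species adds to C2 on the face selected by the chiral diphosphine and water protonates the rhodium enolate, so C2 is set as S under catalyst control. The medium is neutral, so 5 should not racemise through the chalcone.

Step 4
Reactants: 5 (2S)-7-(benzyloxy)-5-methoxy-2-(4-methoxyphenyl)-2,3-dihydro-4H-chromen-4-one
Product: 6 (2S)-7-benzyloxy-4-(tert-butyldimethylsilyloxy)-5-methoxy-2-(4-methoxyphenyl)-2H-chromene
Conditions: TBSOTf (1.3 equiv), Et3N (2 equiv), CH2Cl2, 0 °C; NaHCO3 work-up, Et3N-deactivated silica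
Reagents that add atoms: tert-butyldimethylsilyl trifluoromethanesulfonate, CC(C)(C)[Si](C)(C)OS(=O)(=O)C(F)(F)F
Why: Soft enolisation; the silyl triflate activates the C4 ketone and Et3N removes a C3 proton, so no free enolate is formed that could expel O1 and open ring C. C2 is not touched.

Step 5
Reactants: 6 (2S)-7-benzyloxy-4-(tert-butyldimethylsilyloxy)-5-methoxy-2-(4-methoxyphenyl)-2H-chromene (two molecules)
Product: 7 head-to-head anti photodimer of 6, (2S,3R,4S,2''S,3''R,4''S) in flavonoid numbering: cyclobutane C3–C4–C4''–C3'' cis-fused to both pyran rings, which lie on opposite faces; H3 and H3'' trans; tert-butyldimethylsilyloxy groups on C4 and C4'' trans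
Conditions: thioxanthone (10 mol%), 405 nm LEDs, degassed PhMe (0.5 M), 15–20 °C
Reagents that add atoms: none
Why: Proposed new method: thioxanthone absorbs the 405 nm light, reaches its triplet state (about 65 kcal/mol) and passes the energy to the styrene-like C3=C4 bond of 6, whose triplet adds through C3 to C3 of a second, ground-state molecule to give a 1,4-diradical with both spins on the benzylic, silyloxy-bearing carbons C4 and C4''; after spin inversion these combine to the C4–C4'' bond. The closest known reaction type is the triplet-sensitised head-to-head [2+2] photodimerisation of indenes, 1,2-dihydronaphthalenes and styrenes, which has not been shown for an oxygenated 2H-chromene silyl enol ether. The one ring that closes is the cyclobutane C3–C4–C4''–C3'', formed by radical–radical combination within the 1,4-diradical, the second stage of a stepwise [2+2] cycloaddition. C3 and C3'' are set when the first bond forms: each C3=C4 bond reacts on the face away from the anisyl group on its own C2, as other additions to flav-3-enes do, which gives the 2,3-trans arrangement (3R and 3''R) of the target. C4 and C4'' follow from the ring constraint, because a cyclobutane can only be cis-fused to each pyran ring, so two (2S) molecules that both react on the anti face can only give the C2-symmetric anti dimer with the silyloxy groups trans (4S and 4''S). The step needs head-to-head regioselectivity, which comes from making the first bond between the two unsubstituted carbons so that both radical centres are benzylic and oxygen-stabilised; the head-to-tail dimer is the foreseeable by-product. Light of 405 nm is not absorbed by 6 itself, which avoids the singlet electrocyclic opening of the 2H-chromene to an ortho-quinone methide that would scramble C2, and no enolate is formed, so ring C cannot open by elimination. Toluene disfavours electron transfer from the electron-rich enol ether to the excited sensitiser, and the high concentration and the absence of oxygen favour the bimolecular step.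

Step 6
Reactants: 7 head-to-head anti photodimer of 6
Product: 8 (2S,3R,4S,2''S,3''R,4''S) trans-cyclobutane-1,2-diol: compound 7 with OH in place of both silyloxy groups on C4 and C4''
Conditions: TBAF (3 equiv), AcOH (3 equiv), THF, 0 → 20 °C
Reagents that add atoms: none
Why: Fluoride cleavage of the two tertiary silyl ethers; acetic acid protonates the alkoxides and keeps the medium near neutral, which protects the acid-labile bis-benzylic cyclobutanediol from ionisation. The benzyl ethers are inert and no stereocentre changes.

Step 7
Reactants: 8 trans-cyclobutane-1,2-diol
Product: 9 7,7''-di-O-benzyl ether of the target, (2S,3R,2''S,3''R)-7,7''-bis(benzyloxy)-5,5''-dimethoxy-2,2''-bis(4-methoxyphenyl)-3,3''-bichroman-4,4''-dione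
Conditions: Pb(OAc)4 (1.1 equiv), pyridine, CH2Cl2, 0 → 20 °C
Reagents that add atoms: none
Why: Criegee glycol cleavage; two-electron oxidation of the 1,2-diol breaks C4–C4'' and gives both C4 ketones at once. The trans-diol cannot easily form a cyclic lead ester, but pyridine promotes the open-chain pathway for such diols, and release of cyclobutane strain in a bis-benzylic bond adds driving force. C2, C3, C3'' and C2'' are not touched and end in the stable 2,3-trans arrangement.

Step 8
Reactants: 9 7,7''-di-O-benzyl ether of the target
Product: 10 4',4''',5,5''-tetramethylchamaejasmin, (2S,3R,2''S,3''R)-7,7''-dihydroxy-5,5''-dimethoxy-2,2''-bis(4-methoxyphenyl)-3,3''-bichroman-4,4''-dione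
Conditions: H2 (1 atm), 10% Pd/C, EtOAc–THF, 20 °C
Reagents that add atoms: none
Why: Hydrogenolysis of the two aryl benzyl ethers under neutral conditions, which avoids the base that would epimerise C3 or open ring C. The reaction is stopped after uptake of two equivalents of hydrogen to spare the benzylic C2–O1 bonds.

## Compound list

1 | 5,7-dihydroxy-4H-chromen-4-one | O=c1ccoc2cc(O)cc(O)c12 | starting material
2 | 7-(benzyloxy)-5-hydroxy-4H-chromen-4-one | O=c1ccoc2cc(OCc3ccccc3)cc(O)c12 | intermediate
3 | 7-(benzyloxy)-5-methoxy-4H-chromen-4-one | COc1cc(OCc2ccccc2)cc2occc(=O)c12 | intermediate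
4 | 4-methoxyphenylboronic acid | COc1ccc(B(O)O)cc1 | starting material
5 | (2S)-7-(benzyloxy)-5-methoxy-2-(4-methoxyphenyl)-2,3-dihydro-4H-chromen-4-one | COc1ccc([C@H]2Oc3cc(OCc4ccccc4)cc(OC)c3C(=O)C2)cc1 | intermediate
6 | (2S)-7-benzyloxy-4-(tert-butyldimethylsilyloxy)-5-methoxy-2-(4-methoxyphenyl)-2H-chromene | COc1ccc([C@H]2Oc3cc(OCc4ccccc4)cc(OC)c3C(O[Si](C)(C)C(C)(C)C)=C2)cc1 | intermediate
7 | head-to-head anti photodimer of 6, (2S,3R,4S,2''S,3''R,4''S), cyclobutane C3–C4–C4''–C3'' cis-fused to both pyran rings, silyloxy groups on C4 and C4'' trans | COc1ccc([C@H]2Oc3cc(OCc4ccccc4)cc(OC)c3[C@@]3(O[Si](C)(C)C(C)(C)C)[C@@H]2[C@H]2[C@]3(O[Si](C)(C)C(C)(C)C)c3c(OC)cc(OCc4ccccc4)cc3O[C@@H]2c2ccc(OC)cc2)cc1 | intermediate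
8 | (2S,3R,4S,2''S,3''R,4''S) trans-cyclobutane-1,2-diol corresponding to 7 (OH on C4 and C4'') | COc1ccc([C@H]2Oc3cc(OCc4ccccc4)cc(OC)c3[C@@]3(O)[C@@H]2[C@H]2[C@]3(O)c3c(OC)cc(OCc4ccccc4)cc3O[C@@H]2c2ccc(OC)cc2)cc1 | intermediate
9 | (2S,3R,2''S,3''R)-7,7''-bis(benzyloxy)-5,5''-dimethoxy-2,2''-bis(4-methoxyphenyl)-3,3''-bichroman-4,4''-dione | COc1ccc([C@H]2Oc3cc(OCc4ccccc4)cc(OC)c3C(=O)[C@@H]2[C@H]2C(=O)c3c(OC)cc(OCc4ccccc4)cc3O[C@@H]2c2ccc(OC)cc2)cc1 | intermediate
10 | 4',4''',5,5''-tetramethylchamaejasmin, (2S,3R,2''S,3''R) | COc1ccc([C@H]2Oc3cc(O)cc(OC)c3C(=O)[C@@H]2[C@H]2C(=O)c3c(OC)cc(O)cc3O[C@@H]2c2ccc(OC)cc2)cc1 | target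

## Step count and least certain steps

Total step count: 8. Longest linear sequence: 8 steps (1 → 10); compound 4 enters at step 3.

**Step 5 (key step, proposed new method).**
- What may go wrong: closure of the 1,4-diradical to the fully substituted C4–C4'' bond may be slow, because each carbon carries a silyloxy group and an aryl ring with a peri-methoxy group. The diradical would then fall back to two molecules of 6, or the head-to-tail mode would gain ground.
- Also possible: electron transfer from the electron-rich enol ether to the excited sensitiser with loss of the silyl group; sensitised opening of the chromene with erosion of C2; incomplete facial selectivity at C3; and thermal reversal of 7 on standing, since its C4–C4'' bond is weakened by strain and by two stabilised radical termini. Compound 7 should therefore be kept cold and carried on promptly.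
- Fallback (known chemistry), from 5 to 9: two molecules of 5 are tied through their C4 oxygens by soft enolisation with iPr2Si(OTf)2 and Et3N to give the diisopropylsilyl bis-enol ether F1. Oxidation of F1 with (NH4)2Ce(NO3)6 and NaHCO3 in MeCN at −10 °C is an oxidative coupling of a silyl bis-enol ether, known for tetralone-type aryl ketones. It forms C3–C3'' within a seven-membered tethered arrangement, each C3 reacting trans to its C2 anisyl group, and loses the silicon on work-up. The product is 9, where the route is rejoined; steps 4 to 7 fall away.

**Step 7.**
- What may go wrong: sluggish cleavage, because the trans-diol cannot reach a cyclic lead ester, with oxidation of the electron-rich rings A or acetoxylation α to the new ketones taking over.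
- Fallback, from 8 to 9: anodic oxidation at a carbon anode (Et4NOTs, MeCN–MeOH, 2,6-lutidine), an electro-oxidative glycol cleavage. It runs through an arene radical cation and scission of C4–C4'' and does not depend on the diol geometry. No new compound is made on the way (F0).

**Step 6.**
- What may go wrong: incomplete removal of the two hindered tertiary silyl groups, or ionisation at C4 of the freed diol followed by a pinacol-type ring contraction.
- Fallback, from 5 to 8: a more labile silyl group is used from the start. TESOTf and Et3N convert 5 into the triethylsilyl enol ether F2. Sensitised dimerisation as in step 5 gives the bis(triethylsilyl) dimer F3. Its silyl ethers are cleaved with TBAF and AcOH at −20 °C to give 8, where the route is rejoined.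

**Step 3.**
- What may go wrong: low reactivity of the doubly donor-substituted chromone with competing protodeboronation of 4, a second addition to the ketone of 5, or insufficient enantioselectivity.
- Fallback, from 3 to 5: the same addition with [Rh(OH)(cod)]2 alone gives the racemic flavanone F4. Preparative chromatography on a cellulose tris(3,5-dimethylphenylcarbamate) phase separates 5 from the (2R)-enantiomer F5. F5 can be racemised with mild base through the chalcone and recycled. The route is rejoined at 5, with the configuration assigned by circular dichroism.

## Further compounds

F1 | step 5 | diisopropylsilyl bis-enol ether of 5, bis[(2S)-7-benzyloxy-5-methoxy-2-(4-methoxyphenyl)-2H-chromen-4-yloxy]diisopropylsilane | CC(C)[Si](OC1=C[C@@H](c2ccc(OC)cc2)Oc2cc(OCc3ccccc3)cc(OC)c21)(OC1=C[C@@H](c2ccc(OC)cc2)Oc2cc(OCc3ccccc3)cc(OC)c21)C(C)C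
F0 | step 7 | none | none
F2 | step 6 | (2S)-7-benzyloxy-5-methoxy-2-(4-methoxyphenyl)-4-(triethylsilyloxy)-2H-chromene | COc1ccc([C@H]2Oc3cc(OCc4ccccc4)cc(OC)c3C(O[Si](CC)(CC)CC)=C2)cc1
F3 | step 6 | head-to-head anti photodimer of F2, (2S,3R,4S,2''S,3''R,4''S), triethylsilyloxy groups on C4 and C4'' | COc1ccc([C@H]2Oc3cc(OCc4ccccc4)cc(OC)c3[C@@]3(O[Si](CC)(CC)CC)[C@@H]2[C@H]2[C@]3(O[Si](CC)(CC)CC)c3c(OC)cc(OCc4ccccc4)cc3O[C@@H]2c2ccc(OC)cc2)cc1
F4 | step 3 | racemic 7-(benzyloxy)-5-methoxy-2-(4-methoxyphenyl)-2,3-dihydro-4H-chromen-4-one | COc1ccc(C2Oc3cc(OCc4ccccc4)cc(OC)c3C(=O)C2)cc1
F5 | step 3 | (2R)-7-(benzyloxy)-5-methoxy-2-(4-methoxyphenyl)-2,3-dihydro-4H-chromen-4-one | COc1ccc([C@@H]2Oc3cc(OCc4ccccc4)cc(OC)c3C(=O)C2)cc1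
A1 | alternative 1 | 1,4-bis(4-methoxyphenyl)-2,3-di[(E)-prop-1-enyl]butane-1,4-diol with the configuration of C2, C3, C3'', C2'' of 10 | COc1ccc([C@@H](O)[C@H](/C=C/C)[C@@H](/C=C/C)[C@H](O)c2ccc(OC)cc2)cc1
A2 | alternative 1 | (2R,3E,5E,7R)-2,7-bis(4-methoxybenzyloxy)octa-3,5-diene | COc1ccc(CO[C@H](C)/C=C/C=C/[C@@H](C)OCc2ccc(OC)cc2)cc1
A3 | alternative 2 | 2,3-bis(2-fluoro-6-methoxy-4-triisopropylsilyloxybenzoyl)-1,4-bis(4-methoxyphenyl)butane-1,4-diol with the configuration of C2, C3, C3'', C2'' of 10 | COc1ccc([C@@H](O)[C@H](C(=O)c2c(F)cc(O[Si](C(C)C)(C(C)C)C(C)C)cc2OC)[C@@H](C(=O)c2c(F)cc(O[Si](C(C)C)(C(C)C)C(C)C)cc2OC)[C@H](O)c2ccc(OC)cc2)cc1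
A4 | alternative 2 | cis-fused 3,6-bis(4-methoxyphenyl)tetrahydrofuro[3,4-c]furan-1,4-dione, both aryl groups on the concave face | COc1ccc([C@H]2OC(=O)[C@@H]3[C@H]2C(=O)O[C@@H]3c2ccc(OC)cc2)cc1
A5 | alternative 2 | 2-fluoro-6-methoxy-4-(triisopropylsilyloxy)phenyllithium | [Li]c1c(F)cc(O[Si](C(C)C)(C(C)C)C(C)C)cc1OC
A6 | alternative 3 | 7,7''-bis(trimethylsilyl) ether of 10 | COc1ccc([C@H]2Oc3cc(O[Si](C)(C)C)cc(OC)c3C(=O)[C@@H]2[C@H]2C(=O)c3c(OC)cc(O[Si](C)(C)C)cc3O[C@@H]2c2ccc(OC)cc2)cc1
A7 | alternative 3 | (2S,3R,2'S,3'R)-5,5'-dibromo-2,2'-bis(4-methoxyphenyl)-2,2',3,3'-tetrahydro-[3,3'-bipyran]-4,4'-dione | COc1ccc([C@H]2OC=C(Br)C(=O)[C@@H]2[C@H]2C(=O)C(Br)=CO[C@@H]2c2ccc(OC)cc2)cc1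
A8 | alternative 3 | 1,1-dimethoxy-3-(trimethylsilyloxy)buta-1,3-diene | COC(OC)=CC(=C)O[Si](C)(C)C
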